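**Plan**

1. Labdane numbering is used: ring A is C1–C5 plus C10, ring B is C5–C10, C17 is the carboxyl carbon on C8, C11–C15 is the chain with C16 on C13, and C20 is the methyl on C10. Ring B joins quaternary C10 to C9 beside the carboxyl-bearing C8, so a tertiary C10 radical can add to C9 as the β-carbon of an acrylate whose α-carbon C8 hangs from C5 through C6–C7.
2. Retrosynthesis: the acetate and the C7=C8 double bond are removed first, then the C9–C10 bond (ring B), then C8=C9 (olefination), C7–C8 (phosphonate alkylation) and C5–C6 (Claisen rearrangement).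
3. Forward: ring A is bought as a cyclohexenone and given its C6–C7 arm; the arm is joined to a citronellol-derived aldehyde as a (Z)-acrylate; ring B is closed by hydrogen-atom-transfer radical cyclisation; dehydrogenation, deprotection and acetylation finish the synthesis.
4. Stereochemistry: C13 comes from (S)-citronellol; C5 from a catalytic enantioselective ketone reduction relayed by a suprafacial [3,3] shift; C10 and C9 from the chair transition state of the ring closure, steered by C5 and by the (Z)-alkene.

Key step: step 9

Assumption: both C8 epimers of the cyclised ester serve equally because C8 becomes sp2 again in step 11, and the ester is drawn with the 8β-carboxylate expected from protonation on the α face; 2,4,4-trimethylcyclohex-2-en-1-one and methyl bis(2,2,2-trifluoroethyl)phosphonoacetate are taken as purchased.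

**Route**

Step 1
Reactants: 1 2,4,4-trimethylcyclohex-2-en-1-one
Product: 2 (R)-2,4,4-trimethylcyclohex-2-en-1-ol
Conditions: (S)-2-methyl-CBS-oxazaborolidine (10 mol %), BH3·SMe2, THF, −20 °C; MeOH quench
Reagents that add atoms: none
Why: Corey–Bakshi–Shibata reduction, in which the oxazaborolidine–borane complex binds the ketone with the α-methylalkenyl arm as the large group and delivers hydride to the Si face, setting the (R)-carbinol centre while 1,2-reduction outpaces hydroboration of the trisubstituted alkene.

Step 2
Reactants: 2 (R)-2,4,4-trimethylcyclohex-2-en-1-ol; 3 triethyl orthoacetate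
Product: 6 ethyl 2-[(S)-2,6,6-trimethylcyclohex-2-en-1-yl]acetate, via mixed orthoester 4 (not isolated), via ketene acetal 5 (not isolated)
Conditions: neat 3 (excess), EtCO2H (cat.), 140 °C, EtOH distilled off
Reagents that add atoms: none
Why: Johnson–Claisen rearrangement, in which acid-catalysed exchange and loss of ethanol give ketene acetal 5, whose suprafacial chair-like [3,3] shift forms the C5–C6 bond on the ring face that carried oxygen, so the (R)-carbinol centre is relayed into (S)-C5 as the alkene moves to C1=C10.

Step 3
Reactants: 6 ethyl 2-[(S)-2,6,6-trimethylcyclohex-2-en-1-yl]acetate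
Product: 7 2-[(S)-2,6,6-trimethylcyclohex-2-en-1-yl]ethanol
Conditions: LiAlH4, Et2O, 0 °C
Reagents that add atoms: none
Why: Hydride reduction of an ester to the primary alcohol, which leaves the isolated alkene and the non-enolisable C5 centre untouched.

Step 4
Reactants: 7 2-[(S)-2,6,6-trimethylcyclohex-2-en-1-yl]ethanol
Product: 8 (S)-6-(2-iodoethyl)-1,5,5-trimethylcyclohex-1-ene
Conditions: I2, PPh3, imidazole, CH2Cl2, 0 °C → rt
Reagents that add atoms: iodine, II
Why: Appel-type iodination, in which the alkoxyphosphonium ion formed from PPh3 and I2 is displaced by iodide in an SN2 step at the unhindered primary carbon C7.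

Step 5
Reactants: 8 (S)-6-(2-iodoethyl)-1,5,5-trimethylcyclohex-1-ene; 9 methyl bis(2,2,2-trifluoroethyl)phosphonoacetate
Product: 11 methyl 2-[bis(2,2,2-trifluoroethoxy)phosphoryl]-4-[(S)-2,6,6-trimethylcyclohex-2-en-1-yl]butanoate, via sodium phosphonate 10 (not isolated)
Conditions: 9 (excess), NaH, DMF, 0 °C; then 8, rt → 50 °C
Reagents that add atoms: none
Why: SN2 C-alkylation of a stabilised phosphonoacetate anion by a primary iodide forms the C7–C8 bond, an excess of 9 holding back dialkylation; the new centre at C8 is lost when C8 becomes sp2 in step 8.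

Step 6
Reactants: 12 (S)-citronellol
Product: 13 (S)-citronellyl tert-butyldimethylsilyl ether
Conditions: TBSCl, imidazole, CH2Cl2, rt
Reagents that add atoms: tert-butyldimethylsilyl chloride, CC(C)(C)[Si](C)(C)Cl
Why: Imidazole-promoted silylation of a primary alcohol, chosen because the silyl ether tolerates ozone, amide bases, the iron hydride and peroxide.

Step 7
Reactants: 13 (S)-citronellyl tert-butyldimethylsilyl ether
Product: 15 (S)-6-[(tert-butyldimethylsilyl)oxy]-4-methylhexanal, via ozonide 14 (not isolated)
Conditions: O3, CH2Cl2, −78 °C; then PPh3, −78 °C → rt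
Reagents that add atoms: ozone, [O-][O+]=O
Why: Ozonolysis with reductive work-up, in which cycloaddition of ozone to the electron-rich trisubstituted alkene and recombination give ozonide 14, which PPh3 reduces to the aldehyde (the future C9) without touching C13.

Step 8
Reactants: 11 methyl 2-[bis(2,2,2-trifluoroethoxy)phosphoryl]-4-[(S)-2,6,6-trimethylcyclohex-2-en-1-yl]butanoate; 15 (S)-6-[(tert-butyldimethylsilyl)oxy]-4-methylhexanal
Product: 17 methyl (2Z,6S)-8-[(tert-butyldimethylsilyl)oxy]-6-methyl-2-{2-[(1S)-2,6,6-trimethylcyclohex-2-en-1-yl]ethyl}oct-2-enoate, via potassium phosphonate 16 (not isolated)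
Conditions: KN(SiMe3)2, 18-crown-6, THF, −78 °C; then 15
Reagents that add atoms: none
Why: Still–Gennari olefination, in which the electron-poor trifluoroethyl phosphonate eliminates rapidly from the kinetically favoured adduct, so the trisubstituted alkene should form with the C11 chain cis to the ester and trans to C7, the (Z)-geometry that the ring closure requires.

Step 9
Reactants: 17 methyl (2Z,6S)-8-[(tert-butyldimethylsilyl)oxy]-6-methyl-2-{2-[(1S)-2,6,6-trimethylcyclohex-2-en-1-yl]ethyl}oct-2-enoate
Product: 18 methyl (13S)-15-[(tert-butyldimethylsilyl)oxy]-8αH-labdan-17-oate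
Conditions: Fe(acac)3 (30 mol %), PhSiH3 (slow addition), EtOH/(CH2OH)2 5:1, 60 °C, 0.01 M
Reagents that add atoms: none
Why: The trivalent iron hydride formed from Fe(acac)3 and PhSiH3 transfers a hydrogen atom to C1, the less substituted carbon of the ring A alkene, and the tertiary C10 radical adds to C9, the β-carbon of the tethered acrylate, after which the C8 α-ester radical is reduced by divalent iron and protonated by ethanol; the closest known reaction type is the metal-hydride hydrogen-atom-transfer Giese coupling of unactivated alkenes with acrylates, including its cyclising variants. Ring B closes in a 6-endo-trig mode, since 5-exo attack at the fully substituted, ester-bearing C8 is mismatched in polarity and congested. C10 is set by a chair-like transition state in which the C5–C6 tether is equatorial on ring A and C9 approaches equatorially, so the C20 methyl ends axial and anti to H-5 (trans fusion). C9 is set by the (Z)-alkene: the C11 chain, trans to C7 across C8=C9, takes the equatorial site of the forming chair and becomes 9β, whereas the (E)-isomer would place it axial. C8 is set by protonation on the α face opposite the axial C20 methyl and is of no consequence. The step needs hydrogen-atom transfer to the electron-rich ring alkene in preference to the acrylate and cyclisation faster than radical reduction, which the pairing of a nucleophilic tertiary radical with an electrophilic acrylate, the six-membered tether and the slow addition of silane should secure.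

Step 10
Reactants: 18 methyl (13S)-15-[(tert-butyldimethylsilyl)oxy]-8αH-labdan-17-oate
Product: 20 methyl (13S)-15-[(tert-butyldimethylsilyl)oxy]-8α-(phenylselanyl)labdan-17-oate, via lithium enolate 19 (not isolated)
Conditions: LiN(i-Pr)2, THF, −78 → 0 °C; then PhSeBr, −78 °C
Reagents that add atoms: phenylselenenyl bromide, Br[Se]c1ccccc1
Why: Ester enolate selenenylation, in which LiN(i-Pr)2 removes the only acidic C–H (C8) and PhSeBr is captured on the α face, away from the axial C20 methyl, giving the 8α-selenide.

Step 11
Reactants: 20 methyl (13S)-15-[(tert-butyldimethylsilyl)oxy]-8α-(phenylselanyl)labdan-17-oate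
Product: 22 methyl (13S)-15-[(tert-butyldimethylsilyl)oxy]labd-7-en-17-oate, via selenoxide 21 (not isolated)
Conditions: H2O2 (30% aq.), pyridine, CH2Cl2, 0 °C → rt
Reagents that add atoms: none
Why: Selenoxide syn-elimination, in which oxidation at selenium and a five-membered cyclic transition state remove a cis hydrogen, and the accessible C7 methylene hydrogen should be taken in preference to the neopentyl tertiary C9–H, placing the double bond at C7=C8 in conjugation with the ester.

Step 12
Reactants: 22 methyl (13S)-15-[(tert-butyldimethylsilyl)oxy]labd-7-en-17-oate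
Product: 24 (13S)-15-hydroxylabd-7-en-17-oic acid, via lithium carboxylate 23 (not isolated)
Conditions: LiOH·H2O, THF/MeOH/H2O, 60 °C; then 2 M HCl, THF, rt
Reagents that add atoms: lithium hydroxide, [Li+].[OH-]
Why: Saponification of the conjugated methyl ester followed by acid hydrolysis of the primary silyl ether in the same flask; C9 is not vinylogous to the carboxyl group and so cannot epimerise.

Step 13
Reactants: 24 (13S)-15-hydroxylabd-7-en-17-oic acid
Product: 26 (13S)-15-acetoxylabd-7-en-17-oic acid, via mixed anhydride 25 (not isolated)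
Conditions: Ac2O, pyridine, DMAP (cat.), CH2Cl2, 0 °C → rt; then H2O
Reagents that add atoms: acetic anhydride, CC(=O)OC(C)=O
Why: Pyridine/DMAP-catalysed O-acetylation of the primary alcohol, in which the carboxyl group passes through mixed anhydride 25 and water cleaves it at the unhindered acetyl carbonyl to return the free acid.

**Compound list**

1 | 2,4,4-trimethylcyclohex-2-en-1-one | CC1=CC(C)(C)CCC1=O | starting material
2 | (R)-2,4,4-trimethylcyclohex-2-en-1-ol | O[C@@H]1CCC(C)(C)C=C1C | intermediate
3 | triethyl orthoacetate | CC(OCC)(OCC)OCC | starting material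
4 | mixed orthoester, (R)-6-(1,1-diethoxyethoxy)-1,3,3-trimethylcyclohex-1-ene | CCOC(C)(OCC)O[C@@H]1CCC(C)(C)C=C1C | intermediate
5 | ketene acetal, (R)-6-[(1-ethoxyvinyl)oxy]-1,3,3-trimethylcyclohex-1-ene | C=C(OCC)O[C@@H]1CCC(C)(C)C=C1C | intermediate
6 | ethyl 2-[(S)-2,6,6-trimethylcyclohex-2-en-1-yl]acetate | CCOC(=O)C[C@@H]1C(C)=CCCC1(C)C | intermediate
7 | 2-[(S)-2,6,6-trimethylcyclohex-2-en-1-yl]ethanol | OCC[C@@H]1C(C)=CCCC1(C)C | intermediate
8 | (S)-6-(2-iodoethyl)-1,5,5-trimethylcyclohex-1-ene | ICC[C@@H]1C(C)=CCCC1(C)C | intermediate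
9 | methyl bis(2,2,2-trifluoroethyl)phosphonoacetate | COC(=O)CP(=O)(OCC(F)(F)F)OCC(F)(F)F | starting material
10 | sodium salt of 9 (phosphonate carbanion) | [Na+].COC(=O)[CH-]P(=O)(OCC(F)(F)F)OCC(F)(F)F | intermediate
11 | methyl 2-[bis(2,2,2-trifluoroethoxy)phosphoryl]-4-[(S)-2,6,6-trimethylcyclohex-2-en-1-yl]butanoate (both epimers at the phosphonate-bearing carbon) | COC(=O)C(CC[C@@H]1C(C)=CCCC1(C)C)P(=O)(OCC(F)(F)F)OCC(F)(F)F | intermediate
12 | (S)-citronellol | OCC[C@@H](C)CCC=C(C)C | starting material
13 | (S)-citronellyl tert-butyldimethylsilyl ether | CC(C)(C)[Si](C)(C)OCC[C@@H](C)CCC=C(C)C | intermediate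
14 | ozonide (1,2,4-trioxolane) of 13 | CC(C)(C)[Si](C)(C)OCC[C@@H](C)CCC1OOC(C)(C)O1 | intermediate
15 | (S)-6-[(tert-butyldimethylsilyl)oxy]-4-methylhexanal | CC(C)(C)[Si](C)(C)OCC[C@@H](C)CCC=O | intermediate
16 | potassium salt of 11 (phosphonate carbanion) | [K+].COC(=O)[C-](CC[C@@H]1C(C)=CCCC1(C)C)P(=O)(OCC(F)(F)F)OCC(F)(F)F | intermediate
17 | methyl (2Z,6S)-8-[(tert-butyldimethylsilyl)oxy]-6-methyl-2-{2-[(1S)-2,6,6-trimethylcyclohex-2-en-1-yl]ethyl}oct-2-enoate (cyclisation precursor; C11 chain cis to the ester) | CC1=CCCC(C)(C)[C@@H]1CC/C(C(=O)OC)=C/CC[C@H](C)CCO[Si](C)(C)C(C)(C)C | intermediate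
18 | methyl (13S)-15-[(tert-butyldimethylsilyl)oxy]-8αH-labdan-17-oate (trans-decalin; 5α-H, 9β side chain, 10β-methyl, 8β-CO2Me) | CC(C)(C)[Si](C)(C)OCC[C@@H](C)CC[C@H]1[C@@H](C(=O)OC)CC[C@H]2C(C)(C)CCC[C@]12C | intermediate
19 | lithium enolate of 18 | CC(C)(C)[Si](C)(C)OCC[C@@H](C)CC[C@H]1C(=C(OC)O[Li])CC[C@H]2C(C)(C)CCC[C@]12C | intermediate
20 | methyl (13S)-15-[(tert-butyldimethylsilyl)oxy]-8α-(phenylselanyl)labdan-17-oate | CC(C)(C)[Si](C)(C)OCC[C@@H](C)CC[C@H]1[C@](C(=O)OC)([Se]c3ccccc3)CC[C@H]2C(C)(C)CCC[C@]12C | intermediate
21 | selenoxide of 20 | CC(C)(C)[Si](C)(C)OCC[C@@H](C)CC[C@H]1[C@](C(=O)OC)([Se](=O)c3ccccc3)CC[C@H]2C(C)(C)CCC[C@]12C | intermediate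
22 | methyl (13S)-15-[(tert-butyldimethylsilyl)oxy]labd-7-en-17-oate | CC(C)(C)[Si](C)(C)OCC[C@@H](C)CC[C@H]1C(C(=O)OC)=CC[C@H]2C(C)(C)CCC[C@]12C | intermediate
23 | lithium (13S)-15-[(tert-butyldimethylsilyl)oxy]labd-7-en-17-oate | [Li+].CC(C)(C)[Si](C)(C)OCC[C@@H](C)CC[C@H]1C(C(=O)[O-])=CC[C@H]2C(C)(C)CCC[C@]12C | intermediate
24 | (13S)-15-hydroxylabd-7-en-17-oic acid | OCC[C@@H](C)CC[C@H]1C(C(=O)O)=CC[C@H]2C(C)(C)CCC[C@]12C | intermediate
25 | acetic (13S)-15-acetoxylabd-7-en-17-oic anhydride | CC(=O)OCC[C@@H](C)CC[C@H]1C(C(=O)OC(C)=O)=CC[C@H]2C(C)(C)CCC[C@]12C | intermediate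
26 | (13S)-15-acetoxylabd-7-en-17-oic acid, CNP0412535.1 (5α-H, 9β side chain, 10β-methyl) | CC(=O)OCC[C@@H](C)CC[C@H]1C(C(=O)O)=CC[C@H]2C(C)(C)CCC[C@]12C | target

**Step count and risks**

Total: 13 steps. Longest linear sequence: 11 steps (steps 1–5 and 8–13); steps 6–7 form the side branch.

Steps most likely to fail:

1. Step 9. The C10 radical may be reduced before it cyclises, because 6-endo addition to a β-alkylated acrylate is slow. Reversible hydrogen-atom transfer may also move the ring A alkene toward C5 and erode that centre, or closure through a boat may give cis-fused or 9-epimeric material. The fallback generates the same tertiary radical without any metal hydride and at room temperature. It sets out from 17: Mukaiyama hydration (Co(acac)2, PhSiH3, O2, i-PrOH) should give the C10 tertiary alcohol F1, acylation with methyl chlorooxoacetate (Et3N, DMAP) the methyl oxalate F2, and selective hydrolysis with CsOH the cesium oxalate F3. Visible-light photoredox decarboxylation of F3 (Ir[dF(CF3)ppy]2(dtbbpy)PF6, blue light, DME/DMF, H2O) should then release the C10 radical for the same 6-endo closure onto C9, with reduction and protonation at C8, and the route is rejoined at 18.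

2. Step 11. Syn-elimination may run toward C9 and give the tetrasubstituted C8=C9 isomer, or the congested C8 may resist enolisation and selenenylation in step 10. The fallback replaces both steps by a palladium-enolate dehydrogenation that sets out from 18: lithium 2,2,6,6-tetramethylpiperidide and ZnCl2 give the zinc enolate, which is oxidised with [Pd(C3H5)Cl]2 (cat.) and allyl pivalate in toluene at 60 °C. β-Hydride elimination from the C8-bound palladium enolate is sterically more demanding than the selenoxide elimination and should take the C7 methylene hydrogen; the route is rejoined at 22 (no new compound; F0).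

3. Step 5. Alkylation of the weakly nucleophilic, base-sensitive trifluoroethyl phosphonate anion may be slow or run on to the dialkylated product; the same detour would also cure an inadequate alkene geometry in step 8. The fallback forms the C7–C8 bond by cross-coupling and sets out from 8 and 15. Bromination of 9 (NaH, then Br2) gives methyl bromo[bis(2,2,2-trifluoroethoxy)phosphoryl]acetate F4; its olefination with 15 (KN(SiMe3)2, 18-crown-6, THF, −78 °C) should give methyl (2E,6S)-2-bromo-8-[(tert-butyldimethylsilyl)oxy]-6-methyloct-2-enoate F5, with bromine trans to the chain. Zinc insertion into 8 (Zn, LiCl, THF) gives 2-[(S)-2,6,6-trimethylcyclohex-2-en-1-yl]ethylzinc iodide F6, and Negishi coupling of F5 with F6 (Pd(PPh3)4, THF, 50 °C) proceeds with retention of alkene geometry, rejoining the route at 17.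

**Further compounds**

F1 | step 9 | methyl (2Z,6S)-8-[(tert-butyldimethylsilyl)oxy]-2-{2-[(1S)-2-hydroxy-2,6,6-trimethylcyclohexyl]ethyl}-6-methyloct-2-enoate (both epimers at the carbinol carbon) | CC1(O)CCCC(C)(C)[C@@H]1CC/C(C(=O)OC)=C/CC[C@H](C)CCO[Si](C)(C)C(C)(C)C
F2 | step 9 | methyl oxalate diester of F1 | COC(=O)C(=O)OC1(C)CCCC(C)(C)[C@@H]1CC/C(C(=O)OC)=C/CC[C@H](C)CCO[Si](C)(C)C(C)(C)C
F3 | step 9 | cesium oxalate half-ester of F1 | [Cs+].[O-]C(=O)C(=O)OC1(C)CCCC(C)(C)[C@@H]1CC/C(C(=O)OC)=C/CC[C@H](C)CCO[Si](C)(C)C(C)(C)C
F0 | step 11 | none | none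
F4 | step 5 | methyl bromo[bis(2,2,2-trifluoroethoxy)phosphoryl]acetate | COC(=O)C(Br)P(=O)(OCC(F)(F)F)OCC(F)(F)F
F5 | step 5 | methyl (2E,6S)-2-bromo-8-[(tert-butyldimethylsilyl)oxy]-6-methyloct-2-enoate | COC(=O)/C(Br)=C\CC[C@H](C)CCO[Si](C)(C)C(C)(C)C
F6 | step 5 | 2-[(S)-2,6,6-trimethylcyclohex-2-en-1-yl]ethylzinc iodide | I[Zn]CC[C@@H]1C(C)=CCCC1(C)C
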